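**Plan**

- The target is the (3S)-isoflavanone (at C3: C4 > C2 > C1' > H). Retrosynthesis removes first the silyl group on the 2'-oxygen, then the C3 configuration (back to the racemic ketone through the cis-4-ol), then cuts ring C at O1–C2 and at C4–C4a.
- Enabling feature: in ring C the ether oxygen O1 and the carbonyl carbon C4 sit on the neighbouring carbons C8a and C4a of ring A, and O1 is β to the ketone. C2–C3–C4 is therefore a 2-arylacryloyl unit that the O,C-dianion of a 2-bromophenol can take up in one operation.
- Forward: the ring A piece (iodination, prenyl Stille coupling) and the ring B piece (silylation, enol triflate, aminocarbonylation) are joined with closure of ring C; rings A and B are bought.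
- Stereochemistry: C3 is the only stereocentre. It is formed racemic, set as S by transfer hydrogenation with dynamic kinetic resolution using the (S,S)-TsDPEN ruthenium catalyst, and kept through buffered oxidation and buffered desilylation.

Key step: step 6

**Route**

Step 1
Reactants: 1 2-bromo-5-methoxyphenol
Product: 2 2-bromo-4-iodo-5-methoxyphenol
Conditions: NIS, TsOH (cat.), MeCN, 0 °C to rt
Reagents that add atoms: N-iodosuccinimide, O=C1CCC(=O)N1I
Why: Electrophilic aromatic iodination should go to C4, the only free position para to the hydroxyl and ortho to the methoxy group (C6 lies between the two oxygens and is hindered), so that iodine marks the future prenyl carbon.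

Step 2
Reactants: 2 2-bromo-4-iodo-5-methoxyphenol
Product: 3 2-bromo-5-methoxy-4-(3-methylbut-2-en-1-yl)phenol
Conditions: tributyl(3-methylbut-2-en-1-yl)stannane, Pd(PPh3)4 (5 mol %), DMF, 80 °C
Reagents that add atoms: tributyl(3-methylbut-2-en-1-yl)stannane, CCCC[Sn](CCCC)(CCCC)CC=C(C)C
Why: In this Stille coupling oxidative addition at the aryl iodide is much faster than at the aryl bromide, and allyl transfer with reductive elimination at the unsubstituted terminus should give the linear prenyl arene while the bromine needed in step 6 is kept.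

Step 3
Reactants: 4 1-(2-hydroxy-4-methoxyphenyl)ethan-1-one (paeonol)
Product: 5 1-[2-(tert-butyldimethylsilyloxy)-4-methoxyphenyl]ethan-1-one
Conditions: TBSCl, imidazole, DMAP (cat.), DMF, 40 °C
Reagents that add atoms: tert-butyldimethylsilyl chloride, CC(C)(C)[Si](C)(C)Cl
Why: Imidazole-promoted silyl ether formation masks the 2'-oxygen with a group that tolerates the organolithium, transfer hydrogenation and periodinane steps and leaves under buffered fluoride.

Step 4
Reactants: 5 1-[2-(tert-butyldimethylsilyloxy)-4-methoxyphenyl]ethan-1-one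
Product: 6 1-[2-(tert-butyldimethylsilyloxy)-4-methoxyphenyl]ethenyl trifluoromethanesulfonate
Conditions: Tf2O, 2,6-di-tert-butyl-4-methylpyridine, CH2Cl2, 0 °C to rt
Reagents that add atoms: trifluoromethanesulfonic anhydride, O=S(=O)(OS(=O)(=O)C(F)(F)F)C(F)(F)F
Why: Enol triflate formation by O-triflation of the aryl methyl ketone and loss of a methyl proton to the hindered base avoids a metal enolate that could take the silyl group from the neighbouring oxygen.

Step 5
Reactants: 6 1-[2-(tert-butyldimethylsilyloxy)-4-methoxyphenyl]ethenyl trifluoromethanesulfonate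
Product: 7 2-[2-(tert-butyldimethylsilyloxy)-4-methoxyphenyl]-N-methoxy-N-methylprop-2-enamide
Conditions: Pd(OAc)2 (5 mol %), dppp (6 mol %), CO (1 atm), MeNHOMe·HCl, Et3N, toluene, 60 °C
Reagents that add atoms: carbon monoxide, [C-]#[O+]; N,O-dimethylhydroxylamine hydrochloride, CNOC.Cl
Why: Palladium-catalysed aminocarbonylation of the vinyl triflate (oxidative addition, CO insertion, capture of the acyl complex by the amine) should give the Weinreb amide in which the former ketone carbon is the future C3, the methylene the future C2 and the new carbonyl the future C4.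

Step 6
Reactants: 3 2-bromo-5-methoxy-4-(3-methylbut-2-en-1-yl)phenol; 7 2-[2-(tert-butyldimethylsilyloxy)-4-methoxyphenyl]-N-methoxy-N-methylprop-2-enamide
Product: 11 rac-3-[2-(tert-butyldimethylsilyloxy)-4-methoxyphenyl]-7-methoxy-6-(3-methylbut-2-en-1-yl)-2,3-dihydro-4H-chromen-4-one, via aryllithium phenoxide 8 (not isolated), via tetrahedral adduct 9 (not isolated), via hydroxy enone 10 (not isolated)
Conditions: t-BuLi (3 equiv), THF, −78 °C; then 7, −78 to 0 °C; aq NH4Cl, rt
Reagents that add atoms: none
Why: tert-Butyllithium deprotonates the phenol and exchanges the bromine of 3, and the aryl carbon of the O,C-dilithio species 8 (future C4a) adds to the amide carbonyl of 7 to give the chelated adduct 9, which collapses on the ammonium chloride quench to hydroxy enone 10 (C4–C4a bond); the freed phenol oxygen then adds to the terminal methylene and the enol tautomerises to 11 (O1–C2 bond). The closest known reaction types are the Weinreb ketone synthesis with 2-lithiophenoxides and the spontaneous oxa-Michael closure of 2-hydroxyaryl α-aryl vinyl ketones met in the deoxybenzoin–formaldehyde route to isoflavanones. Ring C closes in the 6-endo-trig mode, the phenol oxygen and the β-carbon being held close by the ortho acyl link. C3 arises by unselective protonation of the enol, so 11 is racemic, which is intended because this α-aryl ketone centre is labile and is set in step 7. The step needs attack at C4a only, carbonyl instead of conjugate addition, a single addition and closure by O1 only: the bromine ortho to the phenol oxygen fixes the site, lithium chelation by the N-methoxy amide with a hard aryllithium at −78 °C favours the carbonyl and stops at the ketone stage, and the silyl group keeps the 2'-oxygen out.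

Step 7
Reactants: 11 rac-3-[2-(tert-butyldimethylsilyloxy)-4-methoxyphenyl]-7-methoxy-6-(3-methylbut-2-en-1-yl)-2,3-dihydro-4H-chromen-4-one
Product: 12 (3S,4S)-3-[2-(tert-butyldimethylsilyloxy)-4-methoxyphenyl]-7-methoxy-6-(3-methylbut-2-en-1-yl)-3,4-dihydro-2H-chromen-4-ol (cis)
Conditions: RuCl[(S,S)-TsDPEN](p-cymene) (2 mol %), HCO2H/Et3N (1:1), EtOAc, 40 °C
Reagents that add atoms: none
Why: In this Noyori–Ikariya transfer hydrogenation with dynamic kinetic resolution the amine–formate medium should racemise C3 through the enol faster than reduction, the (S,S) catalyst delivers hydride to the C4 face that gives the (4S) carbinol as with simple aryl ketones, and only the ketone enantiomer whose C3 aryl group lies anti to the incoming hydride reacts fast, which gives the cis (3S,4S) alcohol.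

Step 8
Reactants: 12 (3S,4S)-3-[2-(tert-butyldimethylsilyloxy)-4-methoxyphenyl]-7-methoxy-6-(3-methylbut-2-en-1-yl)-3,4-dihydro-2H-chromen-4-ol
Product: 13 (3S)-3-[2-(tert-butyldimethylsilyloxy)-4-methoxyphenyl]-7-methoxy-6-(3-methylbut-2-en-1-yl)-2,3-dihydro-4H-chromen-4-one
Conditions: Dess–Martin periodinane, NaHCO3, CH2Cl2, 0 °C to rt
Reagents that add atoms: none
Why: Dess–Martin oxidation removes the C4 hydrogen within the alkoxyperiodinane under buffered, base-free conditions, so the neighbouring C3 centre should not enolise and the acid-sensitive benzylic alcohol should not ionise.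

Step 9
Reactants: 13 (3S)-3-[2-(tert-butyldimethylsilyloxy)-4-methoxyphenyl]-7-methoxy-6-(3-methylbut-2-en-1-yl)-2,3-dihydro-4H-chromen-4-one
Product: 14 (3S)-3-(2-hydroxy-4-methoxyphenyl)-7-methoxy-6-(3-methylbut-2-en-1-yl)-2,3-dihydro-4H-chromen-4-one
Conditions: TBAF, AcOH (1:1.5), THF, 0 °C
Reagents that add atoms: none
Why: In this fluoride-mediated desilylation the phenoxide is protonated at once by acetic acid, so no base able to enolise C3 builds up, and no strong acid is present that could cyclise the 2'-hydroxy ketone.

**Compound list**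

1 | 2-bromo-5-methoxyphenol | COc1ccc(Br)c(O)c1 | starting material
2 | 2-bromo-4-iodo-5-methoxyphenol | COc1cc(O)c(Br)cc1I | intermediate
3 | 2-bromo-5-methoxy-4-(3-methylbut-2-en-1-yl)phenol | COc1cc(O)c(Br)cc1CC=C(C)C | intermediate
4 | 1-(2-hydroxy-4-methoxyphenyl)ethan-1-one (paeonol) | COc1ccc(C(C)=O)c(O)c1 | starting material
5 | 1-[2-(tert-butyldimethylsilyloxy)-4-methoxyphenyl]ethan-1-one | COc1ccc(C(C)=O)c(O[Si](C)(C)C(C)(C)C)c1 | intermediate
6 | 1-[2-(tert-butyldimethylsilyloxy)-4-methoxyphenyl]ethenyl trifluoromethanesulfonate | COc1ccc(C(=C)OS(=O)(=O)C(F)(F)F)c(O[Si](C)(C)C(C)(C)C)c1 | intermediate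
7 | 2-[2-(tert-butyldimethylsilyloxy)-4-methoxyphenyl]-N-methoxy-N-methylprop-2-enamide | COc1ccc(C(=C)C(=O)N(C)OC)c(O[Si](C)(C)C(C)(C)C)c1 | intermediate
8 | lithium 2-lithio-5-methoxy-4-(3-methylbut-2-en-1-yl)phenolate | [Li]Oc1cc(OC)c(CC=C(C)C)cc1[Li] | intermediate
9 | dilithium salt of 2-[2-(tert-butyldimethylsilyloxy)-4-methoxyphenyl]-1-[2-hydroxy-4-methoxy-5-(3-methylbut-2-en-1-yl)phenyl]-1-[methoxy(methyl)amino]prop-2-en-1-ol (racemic tetrahedral adduct) | COc1ccc(C(=C)C(O[Li])(N(C)OC)c2cc(CC=C(C)C)c(OC)cc2O[Li])c(O[Si](C)(C)C(C)(C)C)c1 | intermediate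
10 | 2-[2-(tert-butyldimethylsilyloxy)-4-methoxyphenyl]-1-[2-hydroxy-4-methoxy-5-(3-methylbut-2-en-1-yl)phenyl]prop-2-en-1-one | COc1ccc(C(=C)C(=O)c2cc(CC=C(C)C)c(OC)cc2O)c(O[Si](C)(C)C(C)(C)C)c1 | intermediate
11 | rac-3-[2-(tert-butyldimethylsilyloxy)-4-methoxyphenyl]-7-methoxy-6-(3-methylbut-2-en-1-yl)-2,3-dihydro-4H-chromen-4-one | COc1ccc(C2COc3cc(OC)c(CC=C(C)C)cc3C2=O)c(O[Si](C)(C)C(C)(C)C)c1 | intermediate
12 | (3S,4S)-3-[2-(tert-butyldimethylsilyloxy)-4-methoxyphenyl]-7-methoxy-6-(3-methylbut-2-en-1-yl)-3,4-dihydro-2H-chromen-4-ol (cis) | COc1ccc([C@H]2COc3cc(OC)c(CC=C(C)C)cc3[C@H]2O)c(O[Si](C)(C)C(C)(C)C)c1 | intermediate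
13 | (3S)-3-[2-(tert-butyldimethylsilyloxy)-4-methoxyphenyl]-7-methoxy-6-(3-methylbut-2-en-1-yl)-2,3-dihydro-4H-chromen-4-one | COc1ccc([C@H]2COc3cc(OC)c(CC=C(C)C)cc3C2=O)c(O[Si](C)(C)C(C)(C)C)c1 | intermediate
14 | (3S)-3-(2-hydroxy-4-methoxyphenyl)-7-methoxy-6-(3-methylbut-2-en-1-yl)-2,3-dihydro-4H-chromen-4-one | COc1ccc([C@H]2COc3cc(OC)c(CC=C(C)C)cc3C2=O)c(O)c1 | target

**Step count**

Total steps: 9. Longest linear sequence: 7 steps (steps 3 to 9).

**Steps most likely to fail**

1. Step 6. Conjugate addition of the aryllithium to the acrylamide, or anionic oligomerisation of 7, may outrun addition to the carbonyl group, and the amine set free on the quench may add to the enone. The fallback sets out from 3 and 7 and makes the two bonds one after the other, so that no free acrylamide meets an organolithium. Trimethylphosphine-catalysed oxa-Michael addition of phenol 3 to 7 (MeCN, rt) should give racemic 3-[2-bromo-5-methoxy-4-(3-methylbut-2-en-1-yl)phenoxy]-2-[2-(tert-butyldimethylsilyloxy)-4-methoxyphenyl]-N-methoxy-N-methylpropanamide F1. Bromine–lithium exchange (t-BuLi, THF, −100 °C) then starts a Parham cycloacylation onto the Weinreb amide, and the fallback comes back to the route at 11.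

2. Step 4. The electron-rich 1-arylvinyl triflate may ionise and hydrolyse back to the ketone during work-up or chromatography, and the silyl ether may be lost to triflic acid. The fallback sets out from 3 and 1 and needs neither 6 nor 7. The dianion 8 made from 3 is acylated with commercial N-methoxy-N-methylprop-2-enamide under the conditions of step 6, which should give 7-methoxy-6-(3-methylbut-2-en-1-yl)-2,3-dihydro-4H-chromen-4-one F2. Phenol 1 is silylated (TBSCl, imidazole, DMF) to (2-bromo-5-methoxyphenoxy)(tert-butyl)dimethylsilane F3. Palladium-catalysed α-arylation of ketone F2 with F3 (Pd(OAc)2, P(t-Bu)3·HBF4, K3PO4, toluene, 80 °C) puts ring B on C3, and the fallback comes back to the route at 11.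

3. Step 7. Racemisation at C3 may be slower than reduction, so that the resolution is not dynamic, and the bulky 2'-silyloxyaryl group may erode facial and cis selectivity. The fallback sets out from 11 and sets C3 by enantioselective protonation instead of reduction. O-Acylation of the potassium enolate (KHMDS, allyl chloroformate, THF, −78 °C) should give allyl 3-[2-(tert-butyldimethylsilyloxy)-4-methoxyphenyl]-7-methoxy-6-(3-methylbut-2-en-1-yl)-2H-chromen-4-yl carbonate F4. Palladium-catalysed decarboxylative protonation (Pd2(dba)3, the tert-butyl-PHOX antipode that gives 3S, Meldrum's acid, dioxane, rt) comes back to the route at 13, so that 12 and step 8 are bypassed.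

**Further compounds**

F1 | step 6 | rac-3-[2-bromo-5-methoxy-4-(3-methylbut-2-en-1-yl)phenoxy]-2-[2-(tert-butyldimethylsilyloxy)-4-methoxyphenyl]-N-methoxy-N-methylpropanamide | COc1ccc(C(COc2cc(OC)c(CC=C(C)C)cc2Br)C(=O)N(C)OC)c(O[Si](C)(C)C(C)(C)C)c1
F2 | step 4 | 7-methoxy-6-(3-methylbut-2-en-1-yl)-2,3-dihydro-4H-chromen-4-one | COc1cc2OCCC(=O)c2cc1CC=C(C)C
F3 | step 4 | (2-bromo-5-methoxyphenoxy)(tert-butyl)dimethylsilane | COc1ccc(Br)c(O[Si](C)(C)C(C)(C)C)c1
F4 | step 7 | allyl 3-[2-(tert-butyldimethylsilyloxy)-4-methoxyphenyl]-7-methoxy-6-(3-methylbut-2-en-1-yl)-2H-chromen-4-yl carbonate | COc1ccc(C2=C(OC(=O)OCC=C)c3cc(CC=C(C)C)c(OC)cc3OC2)c(O[Si](C)(C)C(C)(C)C)c1
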